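J, charged at 0.23 mol%, is what I watch in the teal flask: the proposed step E + J → G takes it away, while E + Z + J → X + J needs it.

in all of them: J 0.23 mol%
- teal: E 0.80 M; Z 1.3 equiv; temperature 40 °C; the very flask that is asked about, followed so far
- amber: E 0.40 M; Z 1.3 equiv; temperature 25 °C; run made earlier
- flask: E 0.80 M; Z 1.30 equiv; temperature 40 °C; time 40 min

- teal (time / min: X / %, E / %): 3.00: 21, 78; 8.00: 29, 72; 15.0: 28, 68; 25.0: 34, 69
- amber (time / min: X / %, E / %): 1.33: 2, 98; 3.00: 6, 93; 4.00: 8, 90; 6.00: 11, 89

(each reading ± 1.5 percentage points)

- east: at 40 min raise the temperature by 25 K, then wait 40 min
- south: change nothing and wait 40 min more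
- south-east: at 40 min take out 90% of the X then present, then wait 40 min
- west: at 40 min add J, 50.0% of the amount charged, then wait 40 min

- X that was removed still counts
- the numbers in the tables scatter with a standard deviation of 1.5 percentage points
- steps that have been proposed: E + Z + J -> X + J; E + J -> G
- additions bring no volume worth counting

- X, in percent of the E first charged, at 40 min
- what to do for the largest gain in X; "none" if nothing gains more than 2 percentage points (east / south / south-east / west / none)
- X present, with what was taken out counted in, in percent of the E first charged, after east
- X present, with what was taken out counted in, in percent of the E first charged, after south-east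

Reading down the teal table, X stands at 21% after 3.00 min and 29% after 8.00 min. Its last two readings average 31.0%, while E reads 68% and 69%. So teal stops with E still present and Z charged in excess at 1.3 equiv, which points to J. Across in amber, X at 3.00 min is 6%, less than teal's 21% at that time, and its last reading of 11% shows no stop yet.

I take the fast loss of J as finished and count what it leaves. Dividing 31.0% by 0.23 mol% gives 135, and I call this X made per J charged the turnover budget (turnover number). Teal's reading at 8.00 min is already 93.5% of the level, so I reckon X at 40 min as 31.0%. With the budget reckoned as paid out, I count no gain from waiting or heat, and X is a reactant in neither proposed step, so I reckon east and south-east at 31.0% too. West adds 0.115% of J on the E charged, and the budget, which I leave unscaled for the lower [Z], gives 16 percentage points.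

The forecast, saying “This is catalyst death, not equilibrium”, gives 32%, west as best, 32.5% after east and 32% after south-east, with a west gain of 13 points against my 16 points.

The flask gives 31.5%, then 31.5% after east and 31.5% after south-east, and west gains 16 points. At 40.0 min, J stands at 0% of its charge and G at >99.9%. West's gain per J added is 142, beside my 135, although Z by then stands at 75.8% of its charge.

    E + Z + J → X + J, rate k1*[E]*[Z]*[J]/(1 + ([E]/sat1)) (0.133 M, k = 8.68 M⁻² s⁻¹, Ea = 38.0 kJ mol⁻¹)
    E + J → G (k = 0.00956 M⁻¹ s⁻¹, Ea = 49.0 kJ mol⁻¹)
    (constants at 40 °C)

In a neighbour flask, the same as this one but with 0.39 mol% of J, the budget gives 52.7% X at 40.0 min. The computed X in that neighbour is 54.5%.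

The data are simulated on assumed constants; noise was put on by code.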